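**Plan**

1. Numbering: the decalin follows drimane numbering (rings A and B, C1–C10, C11 on C9, C12 on C8). Ring C is C1'–C6', with C11 on C1', the ketone at C6', the carbinol at C3' and CH2OH on C4'.
2. Enabling feature: ring B (C5–C10) shares the C5–C10 bond with ring A and has three adjacent branch points, the methyl on C10, C11 on C9 and C12 on C8. With a silyloxy group on C8, a ketone at C11 and a C6=C7 bond, ring B is a cyclohexene whose C5–C10 and C8–C9 bonds can be cut together, which opens both rings to one achiral triene.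
3. Cuts, in order: C3'–H (ketone reduction), the C1'–O–C2' epoxide, ring C back to a 4-methoxyphenol, C8=C12 (Wittig), C11H2 back to the aryl ketone, C5–C10 with C8–C9 (intramolecular Diels–Alder), C9–C11 (vinyllithium plus Weinreb amide), C6=C7 (Wittig), C3–C4 (conjugate addition).
4. Forward order: the chain is built (C3–C4, then C6=C7) and joined to the arene (ring C) at C9–C11. Rings A and B close together in step 12, and ring C is dearomatised and oxidised last.
5. Stereochemistry: C5, C9, C10 and the transient C8 arise in the cycloaddition. Their relative configuration comes from the (E)-enone, the (E,E)-diene and the endo geometry, and their absolute configuration from a chiral borate held by the C6' phenol and the C11 ketone. C1'/C2' come from a tartrate-controlled nucleophilic epoxidation, and C3' from hydroxyl-directed hydride delivery anti to the epoxide.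
6. The free C6' phenol is used three times: as anchor for the catalyst, as lever for removing the C11 oxygen, and as trigger of the dearomatisation.

Key step: step 12

Assumption: the sense of induction of the (R)-VANOL borate (step 12) and of D-(−)-diisopropyl tartrate (step 21) is assigned by analogy with simpler substrates. Both antipodes are commercial, so the other one is taken if a first run shows the opposite sense.

**Route**

Step 1
Reactants: 1 4-bromo-2,5-dimethoxybenzaldehyde
Product: 2 (4-bromo-2,5-dimethoxyphenyl)methanol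
Conditions: NaBH4, MeOH, 0 °C
Reagents that add atoms: none
Why: Borohydride reduction of the aryl aldehyde is chemoselective over the aryl bromide and turns the formyl carbon into the future C4' hydroxymethyl carbon.

Step 2
Reactants: 2 (4-bromo-2,5-dimethoxyphenyl)methanol
Product: 3 [(4-bromo-2,5-dimethoxybenzyl)oxy](tert-butyl)diphenylsilane
Conditions: TBDPSCl, imidazole, DMF, rt
Reagents that add atoms: tert-butyl(chloro)diphenylsilane, CC(C)(C)[Si](Cl)(c1ccccc1)c1ccccc1
Why: Imidazole-promoted silylation of a primary benzylic alcohol is routine, and the TBDPS ether is chosen because it tolerates n-BuLi, cold BCl3 and the boron Lewis acid of the key step.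

Step 3
Reactants: 3 [(4-bromo-2,5-dimethoxybenzyl)oxy](tert-butyl)diphenylsilane
Product: 5 4-({[tert-butyl(diphenyl)silyl]oxy}methyl)-N,2,5-trimethoxy-N-methylbenzamide, via aryllithium 4 (not isolated)
Conditions: n-BuLi, THF, −78 °C; then ClC(O)N(OMe)Me, −78 °C to rt
Reagents that add atoms: N-methoxy-N-methylcarbamoyl chloride, CON(C)C(=O)Cl; n-butyllithium, [Li]CCCC (lithium in 4 only)
Why: Bromine–lithium exchange is faster than any attack on the ethers, and carbamoylation of the aryllithium stops at the Weinreb amide, whose carbonyl carbon becomes C11.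

Step 4
Reactants: 5 4-({[tert-butyl(diphenyl)silyl]oxy}methyl)-N,2,5-trimethoxy-N-methylbenzamide
Product: 7 4-({[tert-butyl(diphenyl)silyl]oxy}methyl)-2-hydroxy-N,5-dimethoxy-N-methylbenzamide, via aryloxydichloroborane 6 (not isolated)
Conditions: BCl3 (1.2 equiv), CH2Cl2, −78 to −20 °C; H2O work-up
Reagents that add atoms: boron trichloride, ClB(Cl)Cl (boron and chlorine in 6 only)
Why: In this chelation-directed ether cleavage BCl3 binds the amide carbonyl and the ortho C6' methoxy oxygen, so chloride removes only that methyl group, while the C3' methoxy group has no neighbouring carbonyl and the para acyl group disfavours ionisation of the benzylic silyl ether.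

Step 5
Reactants: 8 (5-chloropent-1-yn-1-yl)trimethylsilane; 9 3-methylbut-2-enal
Product: 12 3,3-dimethyl-8-(trimethylsilyl)oct-7-ynal, via Grignard reagent 10 (not isolated), via trimethylsilyl enol ether 11 (not isolated)
Conditions: Mg, THF, reflux; then CuBr·SMe2 (5 mol %), TMSCl, HMPA, 9, THF, −78 °C; 1 M HCl, 0 °C
Reagents that add atoms: magnesium, [Mg] (in 10 only); chlorotrimethylsilane, C[Si](C)(C)Cl (in 11 only)
Why: Copper-catalysed, chlorosilane-accelerated conjugate addition of a Grignard reagent to a β,β-disubstituted enal forms C3–C4 and the quaternary C4, trapping of the enolate suppresses 1,2-addition, and mild acid frees the aldehyde without touching the alkynylsilane.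

Step 6
Reactants: 12 3,3-dimethyl-8-(trimethylsilyl)oct-7-ynal
Product: 14 3,3-dimethyloct-7-yn-1-ol, via silylated alkynol 13 (not isolated)
Conditions: NaBH4, MeOH, 0 °C; then K2CO3, rt
Reagents that add atoms: none
Why: Borohydride reduction masks the aldehyde as an alcohol that tolerates AlMe3, and carbonate-mediated methanolysis in the same flask removes the alkynyl silyl group (protiodesilylation).

Step 7
Reactants: 14 3,3-dimethyloct-7-yn-1-ol
Product: 16 (E)-8-iodo-3,3,7-trimethyloct-7-en-1-ol, via alkenylalane 15 (not isolated)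
Conditions: AlMe3 (3 equiv), Cp2ZrCl2 (25 mol %), CH2Cl2, 0 °C to rt; then I2, THF, −30 °C
Reagents that add atoms: trimethylaluminium, C[Al](C)C (methyl group; aluminium in 15 only); iodine, II
Why: Negishi zirconium-catalysed methylalumination adds methyl and aluminium syn across the terminal alkyne with the metal at the terminus, and iodinolysis with retention gives the (E)-iodoalkene that fixes the later C9=C10 geometry, the alcohol travelling as its aluminium alkoxide.

Step 8
Reactants: 16 (E)-8-iodo-3,3,7-trimethyloct-7-en-1-ol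
Product: 17 (E)-8-iodo-3,3,7-trimethyloct-7-enal
Conditions: nPr4N[RuO4] (5 mol %), NMO, 4 Å MS, CH2Cl2, rt
Reagents that add atoms: none
Why: Ley–Griffith oxidation takes the primary alcohol to the aldehyde under neutral conditions that leave the iodoalkene alone.

Step 9
Reactants: 17 (E)-8-iodo-3,3,7-trimethyloct-7-enal
Product: 18 (2E,9E)-10-iodo-5,5,9-trimethyldeca-2,9-dienal
Conditions: Ph3P=CHCHO, toluene, 80 °C
Reagents that add atoms: (triphenylphosphoranylidene)acetaldehyde, O=CC=P(c1ccccc1)(c1ccccc1)c1ccccc1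
Why: Wittig olefination with the stabilised formyl ylide adds C7 and C8 and gives the (E)-enal, as stabilised ylides do.

Step 10
Reactants: 18 (2E,9E)-10-iodo-5,5,9-trimethyldeca-2,9-dienal
Product: 19 tert-butyl{[(1E,3E,9E)-10-iodo-5,5,9-trimethyldeca-1,3,9-trien-1-yl]oxy}dimethylsilane
Conditions: TBSOTf, Et3N, CH2Cl2, 0 °C
Reagents that add atoms: tert-butyldimethylsilyl triflate, CC(C)(C)[Si](C)(C)OS(=O)(=O)C(F)(F)F
Why: In this soft γ-enolisation, O-silylation of the enal followed by removal of a C5 proton by Et3N gives the 1-silyloxydiene, the s-trans enal leading to the (1E) enol ether and the bulky quaternary C4 to the (3E) alkene.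

Step 11
Reactants: 19 tert-butyl{[(1E,3E,9E)-10-iodo-5,5,9-trimethyldeca-1,3,9-trien-1-yl]oxy}dimethylsilane; 7 4-({[tert-butyl(diphenyl)silyl]oxy}methyl)-2-hydroxy-N,5-dimethoxy-N-methylbenzamide
Product: 22 (2E,8E,10E)-11-{[tert-butyl(dimethyl)silyl]oxy}-1-[4-({[tert-butyl(diphenyl)silyl]oxy}methyl)-2-hydroxy-5-methoxyphenyl]-3,7,7-trimethylundeca-2,8,10-trien-1-one, via vinyllithium 20 (not isolated), via sodium phenoxide 21 (not isolated)
Conditions: 19, t-BuLi (2 equiv), Et2O, −78 °C; 7, NaH, THF, 0 °C; combine at −78 °C, warm to −10 °C; pH 7 buffer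
Reagents that add atoms: tert-butyllithium, [Li]C(C)(C)C (lithium in 20 only); sodium hydride, [Na+].[H-] (sodium in 21 only)
Why: Iodine–lithium exchange keeps the alkene geometry, and the Weinreb ketone synthesis on the pre-formed phenoxide stops at the chelated tetrahedral adduct, so buffered work-up releases the (E)-2'-hydroxyaryl enone without exposing the TBS dienol ether to acid.

Step 12
Reactants: 22 (2E,8E,10E)-11-{[tert-butyl(dimethyl)silyl]oxy}-1-[4-({[tert-butyl(diphenyl)silyl]oxy}methyl)-2-hydroxy-5-methoxyphenyl]-3,7,7-trimethylundeca-2,8,10-trien-1-one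
Product: 23 [(1R,2S,4aS,8aS)-2-{[tert-butyl(dimethyl)silyl]oxy}-5,5,8a-trimethyl-1,2,4a,5,6,7,8,8a-octahydronaphthalen-1-yl][4-({[tert-butyl(diphenyl)silyl]oxy}methyl)-2-hydroxy-5-methoxyphenyl]methanone (trans-fused 6,7-ene; 5α-H; 8β-OTBS; 9β-aroyl; 10β-methyl)
Conditions: (R)-VANOL [(R)-3,3'-diphenyl-2,2'-binaphthalene-1,1'-diol] (24 mol %), B(OPh)3 (20 mol %), 4 Å MS, PhCF3, 0 to 40 °C
Reagents that add atoms: none
Why: Proposed new method: the ortho phenol and the C11 carbonyl of 22 bind the VANOL borate as a tetracoordinate chelate that holds the enone s-cis and lowers its LUMO, and the 1-silyloxydiene then adds in a concerted, asynchronous [4+2] in which its nucleophilic terminus C5 bonds to the β-carbon C10 slightly ahead of C8–C9 bond formation. The closest known reaction types are the biaryl-diol borate catalysed intermolecular Diels–Alder reaction of 2'-hydroxychalcones and the Lewis-acid-promoted intramolecular Diels–Alder reaction of deca-2,7,9-trienoyl compounds to trans-decalins, whereas an enantioselective intramolecular case on a β,β-disubstituted aryl enone has not been shown. Ring B closes as the six-membered cycloaddition ring through C5–C10 and C8–C9, and ring A closes in the same event as a six-membered carbocycle because the C1–C4 tether folds into a chair between C10 and C5. C9 and C10 are related by suprafacial addition to the (E)-enone (C11 cis to the angular methyl), C5 is set by the transition state with the aroyl group endo and the tether exo (H5 trans to the methyl, trans fusion), C8 by the (E,E)-diene geometry (silyloxy cis to the aroyl group, erased in step 17), and the absolute sense by the vaulted biaryl wall that covers one face of the chelated enone. The step needs regio-, endo and facial selectivity: the tether and the matched polarity (donor on C8, acceptor at C11) allow one orientation only, the chelated carbonyl favours the endo mode, the β-methyl cis to the carbonyl enforces the s-cis enone, and the C4 gem-dimethyl group raises the population of the folded rotamer.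

Step 13
Reactants: 23 the octalin aryl ketone of step 12
Product: 24 [(1R,2S,4aS,8aS)-2-{[tert-butyl(dimethyl)silyl]oxy}-5,5,8a-trimethyldecahydronaphthalen-1-yl][4-({[tert-butyl(diphenyl)silyl]oxy}methyl)-2-hydroxy-5-methoxyphenyl]methanone
Conditions: H2 (1 atm), 5% Rh on Al2O3, EtOAc, rt
Reagents that add atoms: none
Why: Heterogeneous hydrogenation saturates the only isolated disubstituted C=C bond, rhodium on alumina being chosen because it causes little hydrogenolysis or migration at allylic and benzylic C–O bonds, and no stereocentre is formed or touched.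

Step 14
Reactants: 24 the saturated aryl ketone of step 13
Product: 27 2-{[(1R,2S,4aS,8aS)-2-{[tert-butyl(dimethyl)silyl]oxy}-5,5,8a-trimethyldecahydronaphthalen-1-yl]methyl}-5-({[tert-butyl(diphenyl)silyl]oxy}methyl)-4-methoxyphenol, via aryl ethyl carbonate 25 (not isolated), via ortho-quinone methide 26 (not isolated)
Conditions: ClCO2Et, Et3N, THF, 0 °C; then NaBH4, THF/H2O, 0 °C to rt
Reagents that add atoms: ethyl chloroformate, CCOC(=O)Cl (in 25 only)
Why: This is the reductive deoxygenation of an ortho-acylphenol through its carbonate, in which hydride adds to C11, the carbonate migrates to the new alkoxide, the phenoxide expels it to give the ortho-quinone methide and a second hydride adds 1,4, while the C4' silyloxymethyl group, meta to the phenoxide, cannot ionise in this way and C9 is not touched.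

Step 15
Reactants: 27 the 11-deoxy phenol of step 14
Product: 28 (1R,2S,4aS,8aS)-1-[2-hydroxy-4-(hydroxymethyl)-5-methoxybenzyl]-5,5,8a-trimethyldecahydronaphthalen-2-ol
Conditions: n-Bu4NF (4 equiv), THF, 50 °C, argon
Reagents that add atoms: none
Why: Fluoride cleaves both silyl ethers at once, which is more reliable than freeing the hindered axial C8 ether selectively.

Step 16
Reactants: 28 (1R,2S,4aS,8aS)-1-[2-hydroxy-4-(hydroxymethyl)-5-methoxybenzyl]-5,5,8a-trimethyldecahydronaphthalen-2-ol
Product: 29 (1R,2S,4aS,8aS)-1-[2-{[tert-butyl(dimethyl)silyl]oxy}-4-({[tert-butyl(dimethyl)silyl]oxy}methyl)-5-methoxybenzyl]-5,5,8a-trimethyldecahydronaphthalen-2-ol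
Conditions: TBSCl (2.3 equiv), imidazole, DMF, 0 °C
Reagents that add atoms: tert-butyl(chloro)dimethylsilane, CC(C)(C)[Si](C)(C)Cl
Why: Silylation discriminates by steric demand, since the phenol and the primary benzylic alcohol react at 0 °C whereas the axial 8β-hydroxyl group, 1,3-diaxial to the C10 methyl and next to the C9 branch, stays free.

Step 17
Reactants: 29 the bis-silyl ether alcohol of step 16
Product: 30 (1R,4aS,8aS)-1-[2-{[tert-butyl(dimethyl)silyl]oxy}-4-({[tert-butyl(dimethyl)silyl]oxy}methyl)-5-methoxybenzyl]-5,5,8a-trimethyloctahydronaphthalen-2(1H)-one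
Conditions: nPr4N[RuO4] (5 mol %), NMO, 4 Å MS, CH2Cl2, rt
Reagents that add atoms: none
Why: Ley–Griffith oxidation converts the hindered secondary alcohol into the C8 ketone under neutral conditions, the protected phenol is safe from the oxidant, and the equatorial C9 branch is the stable epimer.

Step 18
Reactants: 30 the C8 ketone of step 17
Product: 31 (1S,4aS,8aS)-1-[2-{[tert-butyl(dimethyl)silyl]oxy}-4-({[tert-butyl(dimethyl)silyl]oxy}methyl)-5-methoxybenzyl]-5,5,8a-trimethyl-2-methylidenedecahydronaphthalene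
Conditions: Ph3PCH3Br, n-BuLi, THF, 0 °C; then 30, rt to reflux
Reagents that add atoms: methyltriphenylphosphonium bromide, C[P+](c1ccccc1)(c1ccccc1)c1ccccc1.[Br-]
Why: Wittig methylenation with the small unstabilised ylide is the standard entry to the C8 exocyclic methylene of 9-substituted 8-oxodrimanes, and any enolisation can only return the more stable equatorial C9 epimer.

Step 19
Reactants: 31 the methylidene bis-silyl ether of step 18
Product: 32 5-(hydroxymethyl)-4-methoxy-2-{[(1S,4aS,8aS)-5,5,8a-trimethyl-2-methylidenedecahydronaphthalen-1-yl]methyl}phenol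
Conditions: n-Bu4NF (2.5 equiv), THF, 0 °C, argon
Reagents that add atoms: none
Why: Fluoride removes the aryl and the primary alkyl silyl ether without any acid that could move the exocyclic double bond.

Step 20
Reactants: 32 the aryl drimane phenol of step 19
Product: 33 5-(hydroxymethyl)-4,4-dimethoxy-2-{[(1S,4aS,8aS)-5,5,8a-trimethyl-2-methylidenedecahydronaphthalen-1-yl]methyl}cyclohexa-2,5-dien-1-one
Conditions: PhI(OAc)2, MeOH, 0 °C
Reagents that add atoms: methanol, CO
Why: Oxidative dearomatisation of a 4-methoxyphenol with a hypervalent iodine reagent in methanol captures the phenoxenium ion at the para carbon C3' and gives the quinone dimethyl monoketal faster than the isolated alkene or the primary alcohol can react.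

Step 21
Reactants: 33 the quinone monoketal of step 20
Product: 34 (1S,6R)-4-(hydroxymethyl)-5,5-dimethoxy-1-{[(1S,4aS,8aS)-5,5,8a-trimethyl-2-methylidenedecahydronaphthalen-1-yl]methyl}-7-oxabicyclo[4.1.0]hept-3-en-2-one
Conditions: Ph3COOH, NaN(SiMe3)2, D-(−)-diisopropyl tartrate, toluene, −60 °C
Reagents that add atoms: trityl hydroperoxide, OOC(c1ccccc1)(c1ccccc1)c1ccccc1
Why: In this tartrate-mediated Weitz–Scheffer epoxidation the sodium tartrate binds the C4' hydroxymethyl alkoxide and the trityl peroxide anion and delivers the latter to one face of C2', the only unsubstituted β-carbon of the dienone, ring closure onto C1' sets C1' and C2' together, and the isolated C8=C12 alkene is inert to a nucleophilic oxidant.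

Step 22
Reactants: 34 the epoxy ketal of step 21
Product: 35 (1S,6R)-4-(hydroxymethyl)-1-{[(1S,4aS,8aS)-5,5,8a-trimethyl-2-methylidenedecahydronaphthalen-1-yl]methyl}-7-oxabicyclo[4.1.0]hept-3-ene-2,5-dione
Conditions: 48% aq. HF, MeCN, 0 °C
Reagents that add atoms: water, O
Why: Hydrolysis of the dimethyl ketal with HF, a weak acid, unmasks the C3' ketone without opening the epoxide or moving the exocyclic C8=C12 double bond into the ring.

Step 23
Reactants: 35 the epoxyquinone of step 22
Product: 36 (1S,5S,6S)-5-hydroxy-4-(hydroxymethyl)-1-{[(1S,4aS,8aS)-5,5,8a-trimethyl-2-methylidenedecahydronaphthalen-1-yl]methyl}-7-oxabicyclo[4.1.0]hept-3-en-2-one (target)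
Conditions: NaBH(OAc)3, MeCN/AcOH, −20 to 0 °C
Reagents that add atoms: none
Why: In this hydroxyl-directed (Saksena–Evans type) reduction the C4' CH2OH replaces an acetate on boron and passes hydride through a six-membered transition state to the neighbouring C3' carbonyl only, from the face anti to the epoxide oxygen, so the new hydroxyl group ends cis to the epoxide (3'S), while the C6' ketone beside the quaternary C1' is out of reach and too hindered for this weak hydride.

**Compound list**

1 | 4-bromo-2,5-dimethoxybenzaldehyde | COc1cc(C=O)c(OC)cc1Br | starting material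
2 | (4-bromo-2,5-dimethoxyphenyl)methanol | COc1cc(CO)c(OC)cc1Br | intermediate
3 | [(4-bromo-2,5-dimethoxybenzyl)oxy](tert-butyl)diphenylsilane | COc1cc(CO[Si](c2ccccc2)(c2ccccc2)C(C)(C)C)c(OC)cc1Br | intermediate
4 | aryllithium from 3 (not isolated) | COc1cc(CO[Si](c2ccccc2)(c2ccccc2)C(C)(C)C)c(OC)cc1[Li] | intermediate
5 | 4-(TBDPS-oxymethyl)-N,2,5-trimethoxy-N-methylbenzamide | CON(C)C(=O)c1cc(OC)c(CO[Si](c2ccccc2)(c2ccccc2)C(C)(C)C)cc1OC | intermediate
6 | aryloxydichloroborane from 5 (not isolated) | CON(C)C(=O)c1cc(OC)c(CO[Si](c2ccccc2)(c2ccccc2)C(C)(C)C)cc1OB(Cl)Cl | intermediate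
7 | 4-(TBDPS-oxymethyl)-2-hydroxy-N,5-dimethoxy-N-methylbenzamide | CON(C)C(=O)c1cc(OC)c(CO[Si](c2ccccc2)(c2ccccc2)C(C)(C)C)cc1O | intermediate
8 | (5-chloropent-1-yn-1-yl)trimethylsilane | C[Si](C)(C)C#CCCCCl | starting material
9 | 3-methylbut-2-enal | CC(C)=CC=O | starting material
10 | [5-(trimethylsilyl)pent-4-yn-1-yl]magnesium chloride (not isolated) | C[Si](C)(C)C#CCCC[Mg]Cl | intermediate
11 | trimethylsilyl enol ether of 12, E/Z mixture (not isolated) | C[Si](C)(C)OC=CC(C)(C)CCCC#C[Si](C)(C)C | intermediate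
12 | 3,3-dimethyl-8-(trimethylsilyl)oct-7-ynal | O=CCC(C)(C)CCCC#C[Si](C)(C)C | intermediate
13 | 3,3-dimethyl-8-(trimethylsilyl)oct-7-yn-1-ol (not isolated) | OCCC(C)(C)CCCC#C[Si](C)(C)C | intermediate
14 | 3,3-dimethyloct-7-yn-1-ol | OCCC(C)(C)CCCC#C | intermediate
15 | (E)-alkenyl(dimethyl)alane, alcohol as dimethylaluminium alkoxide (not isolated) | C[Al](C)OCCC(C)(C)CCC/C(C)=C/[Al](C)C | intermediate
16 | (E)-8-iodo-3,3,7-trimethyloct-7-en-1-ol | OCCC(C)(C)CCC/C(C)=C/I | intermediate
17 | (E)-8-iodo-3,3,7-trimethyloct-7-enal | O=CCC(C)(C)CCC/C(C)=C/I | intermediate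
18 | (2E,9E)-10-iodo-5,5,9-trimethyldeca-2,9-dienal | O=C/C=C/CC(C)(C)CCC/C(C)=C/I | intermediate
19 | tert-butyl{[(1E,3E,9E)-10-iodo-5,5,9-trimethyldeca-1,3,9-trien-1-yl]oxy}dimethylsilane | CC(C)(C)[Si](C)(C)O/C=C/C=C/C(C)(C)CCC/C(C)=C/I | intermediate
20 | (E)-vinyllithium from 19 (not isolated) | CC(C)(C)[Si](C)(C)O/C=C/C=C/C(C)(C)CCC/C(C)=C/[Li] | intermediate
21 | sodium phenoxide of 7 (not isolated) | CON(C)C(=O)c1cc(OC)c(CO[Si](c2ccccc2)(c2ccccc2)C(C)(C)C)cc1[O-].[Na+] | intermediate
22 | (2E,8E,10E)-11-(TBS-oxy)-1-[4-(TBDPS-oxymethyl)-2-hydroxy-5-methoxyphenyl]-3,7,7-trimethylundeca-2,8,10-trien-1-one | CC(C)(C)[Si](C)(C)O/C=C/C=C/C(C)(C)CCC/C(C)=C/C(=O)c1cc(OC)c(CO[Si](c2ccccc2)(c2ccccc2)C(C)(C)C)cc1O | intermediate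
23 | (1R,2S,4aS,8aS) trans-octalin aryl ketone: 6,7-ene, 8β-OTBS, 9β-aroyl, 10β-methyl, 5α-H | CC(C)(C)[Si](C)(C)O[C@H]1C=C[C@H]2C(C)(C)CCC[C@]2(C)[C@H]1C(=O)c1cc(OC)c(CO[Si](c2ccccc2)(c2ccccc2)C(C)(C)C)cc1O | intermediate
24 | (1R,2S,4aS,8aS) trans-decalin aryl ketone (6,7-dihydro 23) | CC(C)(C)[Si](C)(C)O[C@H]1CC[C@H]2C(C)(C)CCC[C@]2(C)[C@H]1C(=O)c1cc(OC)c(CO[Si](c2ccccc2)(c2ccccc2)C(C)(C)C)cc1O | intermediate
25 | aryl ethyl carbonate of 24 (not isolated) | CC(C)(C)[Si](C)(C)O[C@H]1CC[C@H]2C(C)(C)CCC[C@]2(C)[C@H]1C(=O)c1cc(OC)c(CO[Si](c2ccccc2)(c2ccccc2)C(C)(C)C)cc1OC(=O)OCC | intermediate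
26 | ortho-quinone methide, C11=C1' and C6'=O (not isolated) | CC(C)(C)[Si](C)(C)O[C@H]1CC[C@H]2C(C)(C)CCC[C@]2(C)[C@H]1C=C1C=C(OC)C(CO[Si](c2ccccc2)(c2ccccc2)C(C)(C)C)=CC1=O | intermediate
27 | 11-deoxy phenol: 8β-OTBS, C4' CH2OTBDPS, free C6' OH | CC(C)(C)[Si](C)(C)O[C@H]1CC[C@H]2C(C)(C)CCC[C@]2(C)[C@H]1Cc1cc(OC)c(CO[Si](c2ccccc2)(c2ccccc2)C(C)(C)C)cc1O | intermediate
28 | (1R,2S,4aS,8aS)-1-[2-hydroxy-4-(hydroxymethyl)-5-methoxybenzyl]-5,5,8a-trimethyldecahydronaphthalen-2-ol | O[C@H]1CC[C@H]2C(C)(C)CCC[C@]2(C)[C@H]1Cc1cc(OC)c(CO)cc1O | intermediate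
29 | bis-TBS ether of 28 with free 8β-OH | O[C@H]1CC[C@H]2C(C)(C)CCC[C@]2(C)[C@H]1Cc1cc(OC)c(CO[Si](C)(C)C(C)(C)C)cc1O[Si](C)(C)C(C)(C)C | intermediate
30 | (1R,4aS,8aS) C8 ketone | O=C1CC[C@H]2C(C)(C)CCC[C@]2(C)[C@H]1Cc1cc(OC)c(CO[Si](C)(C)C(C)(C)C)cc1O[Si](C)(C)C(C)(C)C | intermediate
31 | (1S,4aS,8aS) C8 methylidene bis-TBS ether | C=C1CC[C@H]2C(C)(C)CCC[C@]2(C)[C@H]1Cc1cc(OC)c(CO[Si](C)(C)C(C)(C)C)cc1O[Si](C)(C)C(C)(C)C | intermediate
32 | 5-(hydroxymethyl)-4-methoxy-2-{[(1S,4aS,8aS)-5,5,8a-trimethyl-2-methylidenedecahydronaphthalen-1-yl]methyl}phenol | C=C1CC[C@H]2C(C)(C)CCC[C@]2(C)[C@H]1Cc1cc(OC)c(CO)cc1O | intermediate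
33 | quinone dimethyl monoketal (C6' ketone, C3' ketal) | C=C1CC[C@H]2C(C)(C)CCC[C@]2(C)[C@H]1CC1=CC(OC)(OC)C(CO)=CC1=O | intermediate
34 | (1S,6R) epoxy ketal | C=C1CC[C@H]2C(C)(C)CCC[C@]2(C)[C@H]1C[C@]12O[C@H]1C(OC)(OC)C(CO)=CC2=O | intermediate
35 | (1S,6R) epoxyquinone | C=C1CC[C@H]2C(C)(C)CCC[C@]2(C)[C@H]1C[C@]12O[C@H]1C(=O)C(CO)=CC2=O | intermediate
36 | (1S,5S,6S)-5-hydroxy-4-(hydroxymethyl)-1-{[(1S,4aS,8aS)-5,5,8a-trimethyl-2-methylidenedecahydronaphthalen-1-yl]methyl}-7-oxabicyclo[4.1.0]hept-3-en-2-one | C=C1CC[C@H]2C(C)(C)CCC[C@]2(C)[C@H]1C[C@]12O[C@H]1[C@@H](O)C(CO)=CC2=O | target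

**Step count**

- Total: 23 steps.
- Longest linear sequence: 19 steps (steps 5 to 23, from 8). The arene branch (steps 1 to 4) joins at step 11.

**Steps most likely to fail**

**Step 12.**
- Bond formation between C5 and C10 may be slow, because both carbons lie next to fully substituted centres.
- The dienol silyl group may be lost by proton or silyl transfer to a phenol before cyclisation.
- The borate may turn over slowly or discriminate the enone faces poorly.

The fallback sets out from 22 and gives up catalyst control. Me2AlCl (2.2 equiv, CH2Cl2, −78 to 0 °C) turns the phenol into an aluminium phenoxide chelate and drives the same cycloaddition as an ordinary Lewis-acid-promoted intramolecular Diels–Alder reaction. This should give 23 together with its mirror image, the enantiomeric adduct F1. Acylation of the phenol of this racemate with (1S)-(−)-camphanic chloride (Et3N, DMAP, CH2Cl2) gives the (1S)-camphanate of the wanted adduct F2 and the (1S)-camphanate of the mirror-image adduct F3. These are diastereomers and are separated by chromatography or crystallisation. K2CO3 in MeOH at 0 °C cleaves the aryl ester of F2, and the route is rejoined at 23.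

**Step 21.**
- Facial selectivity may be poor if the bulky chiral drimanylmethyl group on C1' opposes the tartrate.
- The large trityl peroxide may attack C2' only sluggishly.

The fallback sets out from 33 and replaces reagent control by a covalently bound auxiliary. Transketalisation with (2S,4S)-pentane-2,4-diol (PPTS, DME, rt, methanol removed) gives the C2-symmetric spiro-1,3-dioxane monoketal F6, in which one axial methyl group shields one face of the neighbouring C2'. Plain t-BuOOH/DBU epoxidation (CH2Cl2, 0 °C) then gives the epoxy spiroketal F7, any minor face isomer being a separable diastereomer. Hydrolysis with aq. HF in MeCN releases the diol, and the route is rejoined at 35.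

**Step 14.**
- Hydride addition to the crowded C11 ketone may be slower than cleavage of the carbonate.
- The ortho-quinone methide may tautomerise to the C9=C11 styrene before it is reduced.

The fallback sets out from 24 and removes the oxygen by a radical path. LiAlH4 (THF, 0 °C to reflux) gives the C11 carbinol F4 (either epimer serves). 1,1'-Thiocarbonyldiimidazole (toluene, 80 °C) ties the phenol and the carbinol together as the cyclic thionocarbonate F5. Barton–McCombie reduction (Bu3SnH, AIBN, toluene, reflux) breaks the benzylic C11–O bond, and mild basic work-up frees the phenol. The route is rejoined at 27.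

**Further compounds**

F1 | step 12 | enantiomeric adduct (ent-23) | CC(C)(C)[Si](C)(C)O[C@@H]1C=C[C@@H]2C(C)(C)CCC[C@@]2(C)[C@@H]1C(=O)c1cc(OC)c(CO[Si](c2ccccc2)(c2ccccc2)C(C)(C)C)cc1O
F2 | step 12 | (1S)-camphanate of the wanted adduct 23 | CC(C)(C)[Si](C)(C)O[C@H]1C=C[C@H]2C(C)(C)CCC[C@]2(C)[C@H]1C(=O)c1cc(OC)c(CO[Si](c2ccccc2)(c2ccccc2)C(C)(C)C)cc1OC(=O)[C@@]12CC[C@@](C)(C(=O)O1)C2(C)C
F3 | step 12 | (1S)-camphanate of the mirror-image adduct | CC(C)(C)[Si](C)(C)O[C@@H]1C=C[C@@H]2C(C)(C)CCC[C@@]2(C)[C@@H]1C(=O)c1cc(OC)c(CO[Si](c2ccccc2)(c2ccccc2)C(C)(C)C)cc1OC(=O)[C@@]12CC[C@@](C)(C(=O)O1)C2(C)C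
F4 | step 14 | C11 carbinol of 24 (C11 configuration open) | CC(C)(C)[Si](C)(C)O[C@H]1CC[C@H]2C(C)(C)CCC[C@]2(C)[C@H]1C(O)c1cc(OC)c(CO[Si](c2ccccc2)(c2ccccc2)C(C)(C)C)cc1O
F5 | step 14 | cyclic thionocarbonate bridging C11–O and C6'–O | CC(C)(C)[Si](C)(C)O[C@H]1CC[C@H]2C(C)(C)CCC[C@]2(C)[C@H]1C1OC(=S)Oc2cc(CO[Si](c3ccccc3)(c3ccccc3)C(C)(C)C)c(OC)cc21
F6 | step 21 | spiro-1,3-dioxane monoketal from (2S,4S)-pentane-2,4-diol | C=C1CC[C@H]2C(C)(C)CCC[C@]2(C)[C@H]1CC1=CC2(O[C@@H](C)C[C@H](C)O2)C(CO)=CC1=O
F7 | step 21 | epoxy spiroketal | C=C1CC[C@H]2C(C)(C)CCC[C@]2(C)[C@H]1C[C@]12O[C@H]1C1(O[C@@H](C)C[C@H](C)O1)C(CO)=CC2=O
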